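**Assumptions (one line each):**
- The route is written for whichever auxiliary, SAMP or RAMP, delivers the (R)-α-silyloxy centre.
- LDA metalates the hydrazone at the CH2OTBS carbon.
- The Brown methallylborane enantiomer is chosen to give the (S)-carbinol.

## Retrosynthetic overview
1. Target **20** comes from two E-selective cross-metatheses. First, the isoprenyl terminus of lactone **11** couples with (S)-methallyl vinyl carbinol **14**. Then the methallyl terminus of that product couples with 3-(but-3-enyl)furan **18**.
2. Lactone **11** comes from desilylation and acetylation of **9**. Compound **9** is made in the radical key step: SmI2 ketyl–acrylate coupling of the α-silyloxy methyl ketone **7** with methyl acrylate. This forms the quaternary C–CH2 bond, sets the tertiary carbinol centre, and closes the γ-lactone, which is the only ring formed.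
3. Ketone **7** comes from Enders hydrazone alkylation of TBSO-acetone with homoprenyl bromide, which sets C15.
4. The furan enters as 2-(3-furyl)ethanol. The carbinol centre comes from Brown methallylation of acrolein.

## Route

**Step 1**
Reactants: **1** hydroxyacetone
Product: **2** 1-(tert-butyldimethylsilyloxy)propan-2-one
Conditions: TBSCl, imidazole, DMF, 0 °C → rt
Reagents that add atoms: TBSCl, C[Si](C)(C(C)(C)C)Cl
Why: Silylation of the primary alcohol, giving a protected α-oxygenated ketone for the auxiliary-controlled alkylation.

**Step 2**
Reactants: **2**; **3** SAMP or RAMP, the appropriate enantiomer of 1-amino-2-(methoxymethyl)pyrrolidine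
Product: **4** SAMP or RAMP hydrazone of **2**
Conditions: neat, 60 °C, 16 h
Reagents that add atoms: none
Why: Hydrazone condensation creates the chiral azaenolate precursor.

**Step 3**
Reactants: **4**; **5** 4-bromo-2-methylbut-1-ene
Product: **6** alkylated hydrazone (new C15 centre, R)
Conditions: LDA, THF, 0 °C; then **5**, −100 °C → rt
Reagents that add atoms: none
Why: Enders asymmetric α-alkylation. The Li-chelated azaenolate is alkylated from the face set by the pyrrolidine, so the (R) centre at C15 (the future CH–OAc) forms with expected de ≥ 90%. Metalation at the oxygenated carbon is assumed.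

**Step 4**
Reactants: **6**
Product: **7** (R)-3-(TBSO)-6-methylhept-6-en-2-one
Conditions: sat. aq. oxalic acid, Et2O, rt
Reagents that add atoms: water, O
Why: Mild hydrolytic hydrazone cleavage leaves the silyl ether, the 1,1-disubstituted alkene and the α-stereocentre intact; the auxiliary is recovered.

**Step 5 (radical key step)**
Reactants: **7**; **8** methyl acrylate
Product: **9** (S)-5-[(R)-1-(TBSO)-4-methylpent-4-en-1-yl]-5-methyldihydrofuran-2(3H)-one
Conditions: SmI2 (2.5 equiv), t-BuOH (2 equiv), THF, rt; then cat. TsOH, CH2Cl2
Reagents that add atoms: none
Why: SmI2 reduces the ketone to a Sm(III) ketyl radical anion, which adds to the β-carbon of acrylate. The resulting α-ester radical is reduced to the enolate and protonated, and the tertiary Sm-alkoxide closes the γ-lactone (Fukuzawa-type ketyl–olefin coupling). The new quaternary centre is set by Felkin–Anh-type induction from C15. The bulky OTBS group cannot chelate and sits anti to the incoming acrylate, predicting the (R,S) relative configuration of the target. I expect dr of about 4:1 and would remove the minor diastereomer by chromatography.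
Proposed new method: SmI2 ketyl–acrylate lactonization of an α-silyloxy methyl ketone.
- Mechanism: C–O cleavage of α-oxygenated ketones needs a second electron, which should be slow without HMPA, while ketyl addition to excess acrylate is fast. The silyl ether stops Sm chelation, so a Felkin-type rather than a chelate-type outcome is expected.
- Closest known reaction: Fukuzawa ketone–acrylate γ-lactone synthesis.

**Step 6**
Reactants: **9**
Product: **10** (S)-5-[(R)-1-hydroxy-4-methylpent-4-en-1-yl]-5-methyldihydrofuran-2(3H)-one
Conditions: HF·py, pyridine/THF, 0 °C → rt
Reagents that add atoms: none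
Why: Fluoride desilylation under non-basic conditions avoids opening the lactone. No stereocentre is touched.

**Step 7**
Reactants: **10**
Product: **11** acetate of **10**
Conditions: Ac2O, Et3N, DMAP, CH2Cl2, 0 °C
Reagents that add atoms: acetic anhydride, CC(=O)OC(C)=O
Why: Acetylation installs the C15 acetate before the free carbinol is introduced, so no differentiation of the two hydroxyls is needed.

**Step 8**
Reactants: **12** acrolein; **13** methallyl chloride
Product: **14** (S)-2-methylhexa-1,5-dien-4-ol
Conditions: (i) **13**, Mg, THF; (ii) (−)-Ipc2BOMe, −78 °C; (iii) **12**, Et2O, −100 → −78 °C; (iv) NaOH, H2O2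
Reagents that add atoms: hydrogen peroxide, OO (its oxygen becomes the carbinol oxygen)
Why: Brown asymmetric methallylboration proceeds through a chair transition state. The Ipc ligands set the (S) carbinol, expected ≥ 90% ee.

**Step 9**
Reactants: **15** 2-(furan-3-yl)ethanol
Product: **16** 3-(2-iodoethyl)furan
Conditions: PPh3, I2, imidazole, CH2Cl2, 0 °C
Reagents that add atoms: iodine, II
Why: Appel iodination under mild, non-acidic conditions that the furan tolerates.

**Step 10**
Reactants: **16**; **17** vinylmagnesium bromide
Product: **18** 3-(but-3-en-1-yl)furan
Conditions: Li2CuCl4 (5 mol %), THF, −20 → 0 °C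
Reagents that add atoms: none
Why: Cu-catalysed SN2 coupling of a primary alkyl iodide with a vinyl Grignard, giving the terminal-alkene metathesis partner.

**Step 11**
Reactants: **11**; **14** (4 equiv)
Product: **19** (E)-trisubstituted enol-alcohol
Conditions: Hoveyda–Grubbs II (5 mol %), p-benzoquinone (10 mol %), CH2Cl2, 40 °C
Reagents that add atoms: none
Why: Cross-metathesis of the reactive monosubstituted vinyl carbinol **14** with the 1,1-disubstituted isoprenyl alkene of **11** gives the E-trisubstituted allylic alcohol. The E selectivity is thermodynamic; the carbinol centre is untouched.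

**Step 12**
Reactants: **19**; **18** (6 equiv)
Product: **20** 15-acetylirciformonin B
Conditions: Hoveyda–Grubbs II (10 mol %), p-benzoquinone, CH2Cl2, 40 °C
Reagents that add atoms: none
Why: Cross-metathesis of the methallyl terminus (1,1-disubstituted) with terminal alkene **18** gives the second E-trisubstituted alkene. The homoallylic OH assists the reaction. All three stereocentres were set earlier (C15 in Step 3, C-quaternary in Step 5, carbinol in Step 8) and none is epimerizable under these conditions.

## Compound list
1 | hydroxyacetone | CC(=O)CO | starting material
2 | 1-(TBSO)propan-2-one | CC(=O)CO[Si](C)(C)C(C)(C)C | intermediate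
3 | SAMP or RAMP (hand of the auxiliary not drawn in 3, 4 or 6) | COCC1CCCN1N | starting material
4 | SAMP or RAMP hydrazone of 2 | CC(=NN1CCCC1COC)CO[Si](C)(C)C(C)(C)C | intermediate
5 | 4-bromo-2-methylbut-1-ene | C=C(C)CCBr | starting material
6 | alkylated hydrazone | CC(=NN1CCCC1COC)[C@@H](CCC(C)=C)O[Si](C)(C)C(C)(C)C | intermediate
7 | (R)-3-(TBSO)-6-methylhept-6-en-2-one | CC(=O)[C@@H](CCC(C)=C)O[Si](C)(C)C(C)(C)C | intermediate
8 | methyl acrylate | C=CC(=O)OC | starting material
9 | TBS-lactone | CC(C)(C)[Si](C)(C)O[C@H](CCC(C)=C)[C@]1(C)CCC(=O)O1 | intermediate
10 | hydroxy-lactone | O[C@H](CCC(C)=C)[C@]1(C)CCC(=O)O1 | intermediate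
11 | acetoxy-lactone | CC(=O)O[C@H](CCC(C)=C)[C@]1(C)CCC(=O)O1 | intermediate
12 | acrolein | C=CC=O | starting material
13 | methallyl chloride | C=C(C)CCl | starting material
14 | (S)-2-methylhexa-1,5-dien-4-ol | C=C[C@@H](O)CC(C)=C | intermediate
15 | 2-(furan-3-yl)ethanol | OCCc1ccoc1 | starting material
16 | 3-(2-iodoethyl)furan | ICCc1ccoc1 | intermediate
17 | vinylmagnesium bromide | C=C[Mg]Br | starting material
18 | 3-(but-3-en-1-yl)furan | C=CCCc1ccoc1 | intermediate
19 | CM product | CC(=O)O[C@H](CC/C(C)=C/[C@@H](O)CC(C)=C)[C@]1(C)CCC(=O)O1 | intermediate
20 | 15-acetylirciformonin B | CC(=O)O[C@H](CC/C(C)=C/[C@@H](O)C/C(C)=C/CCc1ccoc1)[C@]1(C)CCC(=O)O1 | target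

## Totals
Total steps: 12. Longest linear sequence: 9 (Steps 1–7, 11, 12).

## Three steps most likely to fail
1. **Step 5 (SmI2 coupling).** The α-OTBS group may be cleaved reductively, or dr may be poor.
   - Fallback: set C15 and the quaternary centre together by Shi asymmetric epoxidation of an (E)-Δ-alkenoate, followed by acid-mediated epoxy-acid lactonization. Anti opening with inversion at the tertiary carbon gives the (R,S) lactone.
2. **Step 12 (second cross-metathesis).** E/Z selectivity may be poor, and the trisubstituted alkene may scramble.
   - Fallback: build the right arm by asymmetric propargylation of the enal to a homopropargylic alcohol, then Zr-catalysed methylalumination/I2 to the (E)-vinyl iodide. Couple this with 3-furylethylzinc iodide under Ni or Pd catalysis.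
3. **Step 3 (hydrazone alkylation).** The regiochemistry of metalation may be wrong.
   - Fallback: Carreira alkynylation of 4-methylpent-4-enal, then TBS protection and Markovnikov alkyne hydration, to give ketone **7**.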